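Ring A of the target gibberellin carries oxygen on C10 and on C3, flanking C1–C2, with C19 on C4 lactonised to C10 and ring B fused along C5–C10. This is the footprint of a furan (C10, C1, C2, C3 and its oxygen) that has added across a tethered C4=C5 (Z)-enoate. One intramolecular furan Diels–Alder reaction thus forms C10–C5 and C3–C4, closes rings B and A and sets C10, C5 and C4. The precursor is the C/D bicyclo[3.2.1]octane with a 2-furyl group on C9 and the dienoate arm on C8; the oxygen bridge is later exchanged for the lactone.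

Key step: step 15

Remark: gibberellane numbering (C1–C19) is used for all intermediates, α being the face of the 19,10-lactone (H5, H9 and the C15–C16 bridge are β). In step 4 whichever ligand enantiomer gives the (R) configuration at C9 is taken.

Step 1
Reactants: 1 cyclohex-2-en-1-one
Product: 2 2-iodocyclohex-2-en-1-one
Conditions: I2 (1.5 equiv), pyridine, CH2Cl2, 0 °C → rt
Reagents that add atoms: iodine, II
Why: Conjugate addition of pyridine, iodination of the resulting enolate and loss of pyridinium (α-iodination of an enone by addition–elimination) should give the vinyl iodide cleanly, and no stereocenter is formed.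

Step 2
Reactants: 3 (2-bromoethoxy)(tert-butyl)dimethylsilane
Product: 5 potassium [2-(tert-butyldimethylsilyloxy)ethyl]trifluoroborate, via pinacol boronate 4 (not isolated)
Conditions: B2pin2 (1.5 equiv), CuI (10 mol %), PPh3 (13 mol %), LiOMe (2 equiv), DMF, rt; then aq. KHF2, MeOH, 0 °C
Reagents that add atoms: bis(pinacolato)diboron, CC1(C)OB(OC1(C)C)B1OC(C)(C)C(C)(C)O1; potassium hydrogen difluoride, [K+].F[H-]F
Why: Copper-catalysed borylation of the primary alkyl bromide and fluoride exchange at 0 °C (cold enough to spare the primary silyl ether) give a bench-stable alkyltrifluoroborate, chosen because a 2-silyloxyethyl zinc or magnesium halide is prone to lose ethylene by β-elimination; no stereocenter is formed.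

Step 3
Reactants: 2 2-iodocyclohex-2-en-1-one; 5 potassium [2-(tert-butyldimethylsilyloxy)ethyl]trifluoroborate
Product: 6 2-[2-(tert-butyldimethylsilyloxy)ethyl]cyclohex-2-en-1-one
Conditions: PdCl2(dppf) (5 mol %), Cs2CO3 (3 equiv), toluene/H2O, 80 °C
Reagents that add atoms: none
Why: Suzuki–Miyaura sp2–sp3 coupling, in which zerovalent palladium inserts readily into the carbon–iodine bond of the α-iodoenone, the trifluoroborate transmetalates under aqueous base and the bidentate phosphine favours reductive elimination over β-elimination; no stereocenter is formed.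

Step 4
Reactants: 6 2-[2-(tert-butyldimethylsilyloxy)ethyl]cyclohex-2-en-1-one; 7 furan
Product: 11 tert-butyl{2-[(6R)-6-(furan-2-yl)-2-(trimethylsilyloxy)cyclohex-1-en-1-yl]ethoxy}dimethylsilane, via 2-furyllithium 8 (not isolated), via (furan-2-yl)dimethylaluminium 9 (not isolated), via aluminium enolate 10 (not isolated)
Conditions: 7, n-BuLi, THF, 0 °C; Me2AlCl, −78 → 0 °C; then 6, Cu(O2CC4H3S) (copper thiophene-2-carboxylate, 5 mol %), L (10 mol %, the enantiomer that furnishes (R)-11; L = 1,1′-binaphthalene-2,2′-diyl N,N-bis(1-phenylethyl)phosphoramidite, the diastereomer with the axis unlike both benzylic centres), Et2O, −30 °C; then Me3SiOTf, Et3N, −78 → 0 °C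
Reagents that add atoms: trimethylsilyl trifluoromethanesulfonate, C[Si](C)(C)OS(=O)(=O)C(F)(F)F
Why: Copper-catalysed asymmetric conjugate addition of a heteroaryl dimethylalane (the sp2 group transfers in preference to methyl), in which the phosphoramidite-bound furylcopper species adds to one enantioface of the enone and so sets C9 (R), followed by O-silylation of the regiodefined aluminium enolate.

Step 5
Reactants: 11 tert-butyl{2-[(6R)-6-(furan-2-yl)-2-(trimethylsilyloxy)cyclohex-1-en-1-yl]ethoxy}dimethylsilane; 12 2,3-dibromopropene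
Product: 14 (2S,3R)-2-(2-bromoprop-2-en-1-yl)-2-[2-(tert-butyldimethylsilyloxy)ethyl]-3-(furan-2-yl)cyclohexan-1-one, via lithium enolate 13 (not isolated)
Conditions: MeLi (1.05 equiv), THF, 0 °C → rt; then HMPA, 12, −78 → −20 °C
Reagents that add atoms: none
Why: Methyllithium cleaves only the O–SiMe3 bond to give the regiodefined tetrasubstituted lithium enolate, whose alkylation by the allylic bromide takes place on the face opposite the adjacent pseudoaxial furyl group, which sets the quaternary C8 (S) with the bromoallyl arm trans and the silyloxyethyl arm cis to the furan.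

Step 6
Reactants: 14 (2S,3R)-2-(2-bromoprop-2-en-1-yl)-2-[2-(tert-butyldimethylsilyloxy)ethyl]-3-(furan-2-yl)cyclohexan-1-one
Product: 15 (1R,2R,5S)-1-[2-(tert-butyldimethylsilyloxy)ethyl]-2-(furan-2-yl)-6-methylidenebicyclo[3.2.1]octan-8-one
Conditions: Pd(PPh3)4 (10 mol %), KOt-Bu (1.5 equiv), THF, 65 °C
Reagents that add atoms: none
Why: Intramolecular palladium-catalysed α-alkenylation of a ketone enolate, in which zerovalent palladium adds to the C–Br bond, the ketone can enolise only towards C13 and C–C reductive elimination closes the five-membered ring D, the configuration at C13 being dictated by the bridge (the bond can form only on the face of the axial alkenyl arm).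

Step 7
Reactants: 15 (1R,2R,5S)-1-[2-(tert-butyldimethylsilyloxy)ethyl]-2-(furan-2-yl)-6-methylidenebicyclo[3.2.1]octan-8-one
Product: 17 2-[2-(furan-2-yl)-6-methylidenebicyclo[3.2.1]octan-1-yl]ethan-1-ol (ring configuration as in 15), via hydrazone 16 (not isolated)
Conditions: N2H4·H2O (10 equiv), KOH (8 equiv), diethylene glycol, argon, 130 °C, then 200 °C with distillation of water
Reagents that add atoms: none
Why: Wolff–Kishner reduction (Huang-Minlon procedure), in which the angle-strained bridging ketone condenses readily with hydrazine and the hydrazone loses dinitrogen under hot alkali, conditions under which the furan and the isolated alkene are inert and the primary silyl ether is cleaved by hydroxide; no stereocenter is affected.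

Step 8
Reactants: 17 2-[2-(furan-2-yl)-6-methylidenebicyclo[3.2.1]octan-1-yl]ethan-1-ol
Product: 19 2-(furan-2-yl)-1-(2-hydroxyethyl)bicyclo[3.2.1]octan-6-one, via 16,17-diol 18 (not isolated)
Conditions: OsO4 (2 mol %), NaIO4 (4 equiv), 2,6-lutidine (2 equiv), dioxane/H2O 3:1, rt
Reagents that add atoms: osmium tetroxide, O=[Os](=O)(=O)=O; sodium periodate, [Na+].[O-]I(=O)(=O)=O
Why: Lemieux–Johnson oxidation, in which OsO4 dihydroxylates the exposed 1,1-disubstituted alkene far faster than the aromatic furan and NaIO4 cleaves the diol in situ to the C16 ketone while 2,6-lutidine keeps the medium near neutral; no stereocenter is affected.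

Step 9
Reactants: 19 2-(furan-2-yl)-1-(2-hydroxyethyl)bicyclo[3.2.1]octan-6-one
Product: 20 2-[2-(furan-2-yl)spiro[bicyclo[3.2.1]octane-6,2′-[1,3]dioxolan]-1-yl]ethan-1-ol
Conditions: ethylene glycol (5 equiv), PPTS (10 mol %), benzene, reflux, Dean–Stark trap
Reagents that add atoms: ethane-1,2-diol, OCCO
Why: Acid-catalysed ketalisation with azeotropic removal of water protects the unhindered C16 ketone for the later hydroboration and hydride steps, PPTS being mild enough for the 2-alkylfuran.

Step 10
Reactants: 20 2-[2-(furan-2-yl)spiro[bicyclo[3.2.1]octane-6,2′-[1,3]dioxolan]-1-yl]ethan-1-ol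
Product: 21 2-[2-(furan-2-yl)spiro[bicyclo[3.2.1]octane-6,2′-[1,3]dioxolan]-1-yl]acetaldehyde
Conditions: Dess–Martin periodinane (1.3 equiv), CH2Cl2, 0 °C → rt
Reagents that add atoms: none
Why: Dess–Martin oxidation converts the primary alcohol into the aldehyde under near-neutral conditions that leave the furan and the ketal untouched.

Step 11
Reactants: 21 2-[2-(furan-2-yl)spiro[bicyclo[3.2.1]octane-6,2′-[1,3]dioxolan]-1-yl]acetaldehyde
Product: 23 2-[2-(furan-2-yl)spiro[bicyclo[3.2.1]octane-6,2′-[1,3]dioxolan]-1-yl]prop-2-enal, via Mannich base 22 (not isolated)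
Conditions: CH2=NMe2+ I− (Eschenmoser's salt, 3 equiv), Et3N (5 equiv), CH2Cl2, rt
Reagents that add atoms: N,N-dimethylmethyleneiminium iodide, C=[N+](C)C.[I-]
Why: Mannich reaction of the aldehyde at its only enolisable carbon (C6) with the iminium salt, followed by base-induced β-elimination of dimethylamine, installs C7 as the α-methylene group, so that no stereocenter remains at C6.

Step 12
Reactants: 24 tert-butyl bromoacetate
Product: 25 tert-butyl 2-(diphenoxyphosphoryl)acetate
Conditions: (PhO)2P(O)H (1.0 equiv), Et3N (1.2 equiv), CH2Cl2, 0 °C → rt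
Reagents that add atoms: diphenyl phosphite, O=[PH](Oc1ccccc1)Oc1ccccc1
Why: Michaelis–Becker-type P-alkylation, in which the amine-activated phosphite attacks the reactive α-bromo ester at carbon to form the P–C bond.

Step 13
Reactants: 25 tert-butyl 2-(diphenoxyphosphoryl)acetate
Product: 26 tert-butyl 2-(diphenoxyphosphoryl)propanoate (racemic)
Conditions: NaH (1.0 equiv), MeI (1.1 equiv), DMSO/THF, rt
Reagents that add atoms: iodomethane, CI
Why: C-alkylation of the stabilised phosphonoacetate anion with one equivalent of iodomethane gives the α-methyl phosphonate as the racemate, whose stereocenter is lost in the next step.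

Step 14
Reactants: 23 2-[2-(furan-2-yl)spiro[bicyclo[3.2.1]octane-6,2′-[1,3]dioxolan]-1-yl]prop-2-enal; 26 tert-butyl 2-(diphenoxyphosphoryl)propanoate
Product: 27 tert-butyl (2Z)-4-[2-(furan-2-yl)spiro[bicyclo[3.2.1]octane-6,2′-[1,3]dioxolan]-1-yl]-2-methylpenta-2,4-dienoate
Conditions: 26, NaH, THF, −78 °C; then 23, −78 → 0 °C
Reagents that add atoms: none
Why: Horner–Wadsworth–Emmons olefination with a diaryl phosphonate, whose electron-poor aryloxy groups make elimination from the first-formed adduct fast and so should give the (Z)-trisubstituted alkene (C19 cis to C6), any E isomer being removed by chromatography.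

Step 15
Reactants: 27 tert-butyl (2Z)-4-[2-(furan-2-yl)spiro[bicyclo[3.2.1]octane-6,2′-[1,3]dioxolan]-1-yl]-2-methylpenta-2,4-dienoate
Product: 28 tert-butyl 3α,10α-epoxy-16,16-ethylenedioxy-17,20-dinorgibberella-1,6(7)-dien-19-oate (7-oxanorbornene cycloadduct; 18-methyl β, H5 β)
Conditions: Me2AlCl (1.5 equiv), CH2Cl2, −78 → −20 °C; Et3N, then aq. potassium sodium tartrate, −78 °C → rt
Reagents that add atoms: none
Why: The furan (C10=C1–C2=C3, oxygen between C10 and C3) and the aluminium-complexed C4=C5 bond of the (Z)-2,4-dienoate combine in a concerted, asynchronous [4+2] cycloaddition in which C10–C5 forms ahead of C3–C4, the closest known reaction type being the intramolecular Diels–Alder reaction of 2-alkylfurans with acrylate-type dienophiles on a three-atom tether. Ring B closes as a five-membered carbocycle through the tether C9–C8–C6, which for this tether length is possible only with the tether exo (C6 syn to the oxygen bridge), and ring A closes at the same time as the six-membered ring of a 7-oxanorbornene. C10 and C5 are fixed relative to each other by the exo tether (10-O and C6 cis, H5 on the opposite face), C4 by the Z geometry of the dienophile (C19 cis to C6 and therefore syn to the bridge, 18-methyl endo) and C3 by the bridge itself. The selectivity required is π-facial, the oxygen bridge having to lie on the face of ring B that carries C11 and C14, and it should be secured by the axial furan adopting the rotamer in which its C1–H lies next to the small H9 instead of the C11 methylene, while the quaternary C8 of the rigid bicyclo[3.2.1]octane holds the equatorial dienoate arm gauche to the furan. The Z-configured terminus keeps the dienoate from acting as a diene, C6 is sp2 and cannot epimerise, and the low temperature shifts the reversible cycloaddition towards the adduct, which is carried directly into step 16.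

Step 16
Reactants: 28 tert-butyl 3α,10α-epoxy-16,16-ethylenedioxy-17,20-dinorgibberella-1,6(7)-dien-19-oate
Product: 30 16,16-ethylenedioxy-3α-hydroxy-17,20-dinorgibberella-1,6(7)-dien-19-oic acid 19,10-lactone, via 3-O-trimethylsilyl lactone 29 (not isolated)
Conditions: Me3SiOTf (1.5 equiv), 2,6-lutidine (2.5 equiv), CH2Cl2, −78 → 0 °C; then aq. citric acid, THF, 0 °C
Reagents that add atoms: none
Why: Proposed new method: silylation of the bridge oxygen makes it a leaving group on the tertiary, allylic bridgehead C10 (the C3–O bond is secondary and flanked by the electron-poor C4), the exo tert-butyl ester one carbon away on the same face collapses through its carbonyl oxygen on the C10 end of the ion pair before the cation can delocalise or eliminate, and the dioxolenium ion loses isobutene to the hindered base, so that C10–O is replaced with retention, the former bridge oxygen stays on C3 as the 3α-silyl ether (cleaved on work-up) and no new stereocenter is created; the closest known reaction types are the acid-induced opening of 7-oxanorbornenes at the more substituted bridgehead and the lactonisation of tert-butyl esters onto epoxides or carbocations with loss of isobutene.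

Step 17
Reactants: 30 16,16-ethylenedioxy-3α-hydroxy-17,20-dinorgibberella-1,6(7)-dien-19-oic acid 19,10-lactone
Product: 32 16,16-ethylenedioxy-3α,7-dihydroxy-17,20-dinorgibberell-1-en-19-oic acid 19,10-lactone (C6 epimers), via bis-boryl adduct 31 (not isolated)
Conditions: 9-BBN-H (3 equiv), THF, 0 → 40 °C; then 30% H2O2, pH 7 phosphate buffer, THF/MeOH, 0 °C → rt
Reagents that add atoms: hydrogen peroxide, OO
Why: Hydroboration–oxidation, in which 9-BBN-H adds boron to the terminal carbon (C7) of the 1,1-disubstituted alkene much faster than to the cis-disubstituted ring alkene and does not reduce the lactone, and hydrogen peroxide at pH 7 oxidises the C–B bond without exposing the allylic 19,10-lactone and its β-hydroxyl to base; the configuration formed at C6 is not controlled here and is corrected in step 18.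

Step 18
Reactants: 32 16,16-ethylenedioxy-3α,7-dihydroxy-17,20-dinorgibberell-1-en-19-oic acid 19,10-lactone (C6 epimers)
Product: 34 16,16-ethylenedioxy-3,7-dioxo-17,20-dinorgibberell-1-en-19-oic acid 19,10-lactone (6β-formyl), via C6-epimeric keto aldehyde 33 (not isolated)
Conditions: Dess–Martin periodinane (3 equiv), CH2Cl2, rt; filtration through silica; then DBU (0.2 equiv), CH2Cl2, 0 °C → rt
Reagents that add atoms: none
Why: Dess–Martin oxidation of both alcohols gives the 1-en-3-one (which removes the wrongly configured C3 centre) and the 7-aldehyde, and DBU then equilibrates the only enolisable position, C6, to the epimer in which the formyl group is trans to the C5–C4 bond (6β), the less crowded arrangement on ring B.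

Step 19
Reactants: 34 16,16-ethylenedioxy-3,7-dioxo-17,20-dinorgibberell-1-en-19-oic acid 19,10-lactone (6β-formyl)
Product: 35 16,16-ethylenedioxy-3-oxo-17,20-dinorgibberell-1-ene-7,19-dioic acid 19,10-lactone
Conditions: NaClO2 (3 equiv), NaH2PO4 (3 equiv), 2-methylbut-2-ene (20 equiv), t-BuOH/H2O, 0 °C → rt
Reagents that add atoms: sodium chlorite, [Na+].[O-]Cl=O
Why: Pinnick oxidation converts the aldehyde into the carboxylic acid at about pH 4 without epimerising C6 or attacking the enone, the alkene scavenger removing hypochlorite.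

Step 20
Reactants: 35 16,16-ethylenedioxy-3-oxo-17,20-dinorgibberell-1-ene-7,19-dioic acid 19,10-lactone
Product: 36 16,16-ethylenedioxy-1β,2β-dihydroxy-3-oxo-17,20-dinorgibberellane-7,19-dioic acid 19,10-lactone
Conditions: OsO4 (5 mol %), N-methylmorpholine N-oxide (1.5 equiv), acetone/H2O 4:1, rt
Reagents that add atoms: osmium tetroxide, O=[Os](=O)(=O)=O; N-methylmorpholine N-oxide, C[N+]1([O-])CCOCC1; water, O
Why: Catalytic osmium tetroxide dihydroxylation of the enone, which should take place on the β face because the lactone bridge and the axial allylic C10–O bond lie on the α face of ring A, should set C1 and C2 as the 1β,2β-diol.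

Step 21
Reactants: 36 16,16-ethylenedioxy-1β,2β-dihydroxy-3-oxo-17,20-dinorgibberellane-7,19-dioic acid 19,10-lactone
Product: 38 1β,2β,3β-trihydroxy-16-oxo-17,20-dinorgibberellane-7,19-dioic acid 19,10-lactone (16-norketone of the target), via triol ketal acid 37 (not isolated)
Conditions: K[s-Bu3BH] (potassium tri-sec-butylborohydride, 5 equiv), THF, −78 °C; then 2 M HCl, THF/H2O, rt
Reagents that add atoms: water, O
Why: Reduction with a bulky trialkylborohydride, which delivers hydride along the equatorial trajectory on the α side because the axial 1β-oxygen blocks axial attack from the β face, should set the axial 3β-hydroxyl at −78 °C before the 1-alkoxide can undergo retro-aldol cleavage, and aqueous acid then hydrolyses the dioxolane to the C16 ketone.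

Step 22
Reactants: 38 1β,2β,3β-trihydroxy-16-oxo-17,20-dinorgibberellane-7,19-dioic acid 19,10-lactone
Product: 41 1β,2β,3β-trihydroxy-20-norgibberell-16-ene-7,19-dioic acid 19,10-lactone (the target gibberellin), via persilylated norketone 39 (not isolated), via persilylated target 40 (not isolated)
Conditions: MeC(OSiMe3)=NSiMe3 (6 equiv), THF, rt; then Ph3P=CH2 (5 equiv, from Ph3PCH3Br and KN(SiMe3)2), THF, 0 °C → rt; then aq. citric acid, THF/MeOH, rt
Reagents that add atoms: methylenetriphenylphosphorane, C=P(c1ccccc1)(c1ccccc1)c1ccccc1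
Why: Wittig methylenation of the C16 ketone with excess ylide, carried out on the persilylated substrate so that no free 3-alkoxide can trigger retro-aldol epimerisation next to the lactone, followed by mild acidic desilylation; no stereocenter is affected.

Compound list
1 | cyclohex-2-en-1-one | O=C1C=CCCC1 | starting material
2 | 2-iodocyclohex-2-en-1-one | O=C1CCCC=C1I | intermediate
3 | (2-bromoethoxy)(tert-butyl)dimethylsilane | BrCCO[Si](C)(C)C(C)(C)C | starting material
4 | tert-butyldimethyl[2-(4,4,5,5-tetramethyl-1,3,2-dioxaborolan-2-yl)ethoxy]silane | CC(C)(C)[Si](C)(C)OCCB1OC(C)(C)C(C)(C)O1 | intermediate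
5 | potassium [2-(tert-butyldimethylsilyloxy)ethyl]trifluoroborate | [K+].F[B-](F)(F)CCO[Si](C)(C)C(C)(C)C | intermediate
6 | 2-[2-(tert-butyldimethylsilyloxy)ethyl]cyclohex-2-en-1-one | O=C1CCCC=C1CCO[Si](C)(C)C(C)(C)C | intermediate
7 | furan | c1ccoc1 | starting material
8 | 2-furyllithium | [Li]c1ccco1 | intermediate
9 | (furan-2-yl)dimethylaluminium | C[Al](C)c1ccco1 | intermediate
10 | dimethylaluminium (3R)-2-[2-(tert-butyldimethylsilyloxy)ethyl]-3-(furan-2-yl)cyclohex-1-en-1-olate | C[Al](C)OC1=C(CCO[Si](C)(C)C(C)(C)C)[C@H](c2ccco2)CCC1 | intermediate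
11 | tert-butyl{2-[(6R)-6-(furan-2-yl)-2-(trimethylsilyloxy)cyclohex-1-en-1-yl]ethoxy}dimethylsilane | C[Si](C)(C)OC1=C(CCO[Si](C)(C)C(C)(C)C)[C@H](c2ccco2)CCC1 | intermediate
12 | 2,3-dibromopropene | C=C(Br)CBr | starting material
13 | lithium (3R)-2-[2-(tert-butyldimethylsilyloxy)ethyl]-3-(furan-2-yl)cyclohex-1-en-1-olate | [Li]OC1=C(CCO[Si](C)(C)C(C)(C)C)[C@H](c2ccco2)CCC1 | intermediate
14 | (2S,3R)-2-(2-bromoprop-2-en-1-yl)-2-[2-(tert-butyldimethylsilyloxy)ethyl]-3-(furan-2-yl)cyclohexan-1-one | C=C(Br)C[C@]1(CCO[Si](C)(C)C(C)(C)C)C(=O)CCC[C@H]1c1ccco1 | intermediate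
15 | (1R,2R,5S)-1-[2-(tert-butyldimethylsilyloxy)ethyl]-2-(furan-2-yl)-6-methylidenebicyclo[3.2.1]octan-8-one | C=C1C[C@]2(CCO[Si](C)(C)C(C)(C)C)C(=O)[C@H]1CC[C@H]2c1ccco1 | intermediate
16 | hydrazone of 15 at the C8 (gibberellane C14) carbonyl | C=C1C[C@]2(CCO[Si](C)(C)C(C)(C)C)C(=NN)[C@H]1CC[C@H]2c1ccco1 | intermediate
17 | 2-[2-(furan-2-yl)-6-methylidenebicyclo[3.2.1]octan-1-yl]ethan-1-ol (ring configuration as in 15) | C=C1C[C@]2(CCO)C[C@H]1CC[C@H]2c1ccco1 | intermediate
18 | 2-(furan-2-yl)-1-(2-hydroxyethyl)-6-(hydroxymethyl)bicyclo[3.2.1]octan-6-ol (C6 of the bicycle unassigned, ring configuration as in 15) | OCC1(O)C[C@]2(CCO)C[C@H]1CC[C@H]2c1ccco1 | intermediate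
19 | 2-(furan-2-yl)-1-(2-hydroxyethyl)bicyclo[3.2.1]octan-6-one (ring configuration as in 15) | O=C1C[C@]2(CCO)C[C@H]1CC[C@H]2c1ccco1 | intermediate
20 | 2-[2-(furan-2-yl)spiro[bicyclo[3.2.1]octane-6,2′-[1,3]dioxolan]-1-yl]ethan-1-ol (ring configuration as in 15) | C1COC2(O1)C[C@]3(CCO)C[C@H]2CC[C@H]3c1ccco1 | intermediate
21 | 2-[2-(furan-2-yl)spiro[bicyclo[3.2.1]octane-6,2′-[1,3]dioxolan]-1-yl]acetaldehyde | C1COC2(O1)C[C@]3(CC=O)C[C@H]2CC[C@H]3c1ccco1 | intermediate
22 | 3-(dimethylamino)-2-[2-(furan-2-yl)spiro[bicyclo[3.2.1]octane-6,2′-[1,3]dioxolan]-1-yl]propanal (side-chain centre unassigned) | C1COC2(O1)C[C@]3(C(CN(C)C)C=O)C[C@H]2CC[C@H]3c1ccco1 | intermediate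
23 | 2-[2-(furan-2-yl)spiro[bicyclo[3.2.1]octane-6,2′-[1,3]dioxolan]-1-yl]prop-2-enal | C1COC2(O1)C[C@]3(C(=C)C=O)C[C@H]2CC[C@H]3c1ccco1 | intermediate
24 | tert-butyl bromoacetate | BrCC(=O)OC(C)(C)C | starting material
25 | tert-butyl 2-(diphenoxyphosphoryl)acetate | CC(C)(C)OC(=O)CP(=O)(Oc1ccccc1)Oc1ccccc1 | intermediate
26 | tert-butyl 2-(diphenoxyphosphoryl)propanoate (racemic) | CC(C(=O)OC(C)(C)C)P(=O)(Oc1ccccc1)Oc1ccccc1 | intermediate
27 | tert-butyl (2Z)-4-[2-(furan-2-yl)spiro[bicyclo[3.2.1]octane-6,2′-[1,3]dioxolan]-1-yl]-2-methylpenta-2,4-dienoate | C1COC2(O1)C[C@]3(C(=C)/C=C(/C)C(=O)OC(C)(C)C)C[C@H]2CC[C@H]3c1ccco1 | intermediate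
28 | tert-butyl 3α,10α-epoxy-16,16-ethylenedioxy-17,20-dinorgibberella-1,6(7)-dien-19-oate | C1COC2(O1)C[C@]34C[C@H]2CC[C@H]3[C@@]12O[C@H](C=C2)[C@@](C)(C(=O)OC(C)(C)C)[C@H]1C4=C | intermediate
29 | 16,16-ethylenedioxy-3α-(trimethylsilyloxy)-17,20-dinorgibberella-1,6(7)-dien-19-oic acid 19,10-lactone | C1COC2(O1)C[C@]34C[C@H]2CC[C@H]3[C@@]12OC(=O)[C@@](C)([C@H]1C4=C)[C@H](O[Si](C)(C)C)C=C2 | intermediate
30 | 16,16-ethylenedioxy-3α-hydroxy-17,20-dinorgibberella-1,6(7)-dien-19-oic acid 19,10-lactone | C1COC2(O1)C[C@]34C[C@H]2CC[C@H]3[C@@]12OC(=O)[C@@](C)([C@H]1C4=C)[C@H](O)C=C2 | intermediate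
31 | 7-(9-borabicyclo[3.3.1]nonan-9-yl) 3α-O-(9-borabicyclo[3.3.1]nonan-9-yl) derivative of the 1-ene 19,10-lactone (C6 epimers) | C1COC2(O1)C[C@]34C[C@H]2CC[C@H]3[C@@]12OC(=O)[C@@](C)([C@H]1C4CB5C6CCCC5CCC6)[C@H](OB5C6CCCC5CCC6)C=C2 | intermediate
32 | 16,16-ethylenedioxy-3α,7-dihydroxy-17,20-dinorgibberell-1-en-19-oic acid 19,10-lactone (C6 epimers) | C1COC2(O1)C[C@]34C[C@H]2CC[C@H]3[C@@]12OC(=O)[C@@](C)([C@H]1C4CO)[C@H](O)C=C2 | intermediate
33 | 16,16-ethylenedioxy-3,7-dioxo-17,20-dinorgibberell-1-en-19-oic acid 19,10-lactone (C6 epimers) | C1COC2(O1)C[C@]34C[C@H]2CC[C@H]3[C@@]12OC(=O)[C@@](C)([C@H]1C4C=O)C(=O)C=C2 | intermediate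
34 | 16,16-ethylenedioxy-3,7-dioxo-17,20-dinorgibberell-1-en-19-oic acid 19,10-lactone (6β-formyl) | C1COC2(O1)C[C@]34C[C@H]2CC[C@H]3[C@@]12OC(=O)[C@@](C)([C@H]1[C@@H]4C=O)C(=O)C=C2 | intermediate
35 | 16,16-ethylenedioxy-3-oxo-17,20-dinorgibberell-1-ene-7,19-dioic acid 19,10-lactone | C1COC2(O1)C[C@]34C[C@H]2CC[C@H]3[C@@]12OC(=O)[C@@](C)([C@H]1[C@@H]4C(=O)O)C(=O)C=C2 | intermediate
36 | 16,16-ethylenedioxy-1β,2β-dihydroxy-3-oxo-17,20-dinorgibberellane-7,19-dioic acid 19,10-lactone | C1COC2(O1)C[C@]34C[C@H]2CC[C@H]3[C@@]12OC(=O)[C@@](C)([C@H]1[C@@H]4C(=O)O)C(=O)[C@@H](O)[C@H]2O | intermediate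
37 | 16,16-ethylenedioxy-1β,2β,3β-trihydroxy-17,20-dinorgibberellane-7,19-dioic acid 19,10-lactone | C1COC2(O1)C[C@]34C[C@H]2CC[C@H]3[C@@]12OC(=O)[C@@](C)([C@H]1[C@@H]4C(=O)O)[C@@H](O)[C@@H](O)[C@H]2O | intermediate
38 | 1β,2β,3β-trihydroxy-16-oxo-17,20-dinorgibberellane-7,19-dioic acid 19,10-lactone | O=C1C[C@]23C[C@H]1CC[C@H]2[C@@]12OC(=O)[C@@](C)([C@H]1[C@@H]3C(=O)O)[C@@H](O)[C@@H](O)[C@H]2O | intermediate
39 | trimethylsilyl ester 1,2,3-tris(trimethylsilyl) ether of 38 | O=C1C[C@]23C[C@H]1CC[C@H]2[C@@]12OC(=O)[C@@](C)([C@H]1[C@@H]3C(=O)O[Si](C)(C)C)[C@@H](O[Si](C)(C)C)[C@@H](O[Si](C)(C)C)[C@H]2O[Si](C)(C)C | intermediate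
40 | trimethylsilyl ester 1,2,3-tris(trimethylsilyl) ether of 41 | C=C1C[C@]23C[C@H]1CC[C@H]2[C@@]12OC(=O)[C@@](C)([C@H]1[C@@H]3C(=O)O[Si](C)(C)C)[C@@H](O[Si](C)(C)C)[C@@H](O[Si](C)(C)C)[C@H]2O[Si](C)(C)C | intermediate
41 | 1β,2β,3β-trihydroxy-20-norgibberell-16-ene-7,19-dioic acid 19,10-lactone (the target gibberellin) | C=C1C[C@]23C[C@H]1CC[C@H]2[C@@]12OC(=O)[C@@](C)([C@H]1[C@@H]3C(=O)O)[C@@H](O)[C@@H](O)[C@H]2O | target

Total steps: 22. Longest linear sequence: 19 steps (steps 1, 3 to 11 and 14 to 22, from cyclohex-2-en-1-one).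

Steps most likely to fail

1. Step 16 (Proposed new method). The ionised bridgehead may be captured at C2 instead of C10 (allylic transposition to a 19,2-lactone), may lose a proton or draw in the 6-methylene, and the silyl triflate may cleave the dioxolane. The fallback uses known chemistry, avoids any cation and keeps the C10–O bond instead of replacing it. It sets out from 28 and comes back at 37. Nickel-catalysed hydroalumination of the strained alkene (i-Bu2AlH added slowly, Ni(C8H12)2 (bis(cycloocta-1,5-diene)nickel), 1,4-bis(diphenylphosphino)butane, toluene) should place aluminium on C2, the olefinic carbon remote from the substituted bridgehead; β-alkoxide elimination then cleaves C3–O, and on warming the 10-alkoxide closes onto the cis tert-butyl ester to give 16,16-ethylenedioxy-17,20-dinorgibberella-2,6(7)-dien-19-oic acid 19,10-lactone F1. The operations of steps 17 to 19 (9-BBN-H then buffered H2O2; Dess–Martin periodinane then DBU; NaClO2) convert F1 into the 7-alcohol F2, the 6β-aldehyde F3 and the 2-ene 7-acid F4. Allylic hydroxylation with SeO2 and t-BuOOH, which can take place only at C1 and on the open β face, gives the 1β-hydroxy-2-ene acid F5. Hydroxyl-directed dihydroxylation of the 2,3-double bond (OsO4, N,N,N′,N′-tetramethylethylenediamine, CH2Cl2, −78 °C, then aq. Na2SO3), in which the 1β-hydroxyl and the open β face act in the same sense, gives 37, which enters the acid hydrolysis of step 21.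

2. Step 15. The cycloaddition–cycloreversion equilibrium may lie on the side of the open dienoate for this trisubstituted ester dienophile, the π-facial preference may be small, and the Lewis acid may isomerise or oligomerise the dienoate. The fallback raises the dienophile to the aldehyde level, so that the ring closure can run at a temperature where the adduct is favoured; it sets out from 27 and comes back at 30. Reduction with i-Bu2AlH gives the (Z)-dienol F6 and MnO2 the (Z)-dienal F7, which is used at once. Me2AlCl at −78 °C should then close the formyl 7-oxanorbornene F8 in the same exo mode, and NaClO2 oxidation gives the bridged carboxylic acid F9. F9 is treated with camphorsulfonic acid (10 mol %) in dry CH2Cl2 at 0 °C, where the free carboxyl group on the bridge face opens the protonated oxygen bridge at C10 and gives 30 directly.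

3. Step 4. The α-substituted enone may react sluggishly with the furyl alane and the enantioface discrimination may be insufficient. The fallback sets C9 on the unsubstituted enone; it sets out from 1 and 7 and comes back at 11. Rhodium-catalysed asymmetric 1,4-addition of (2-furyl)Ti(Oi-Pr)3 (from 8 and ClTi(Oi-Pr)3) to 1 with [Rh(OH)((R)-BINAP)]2, followed by silylation of the titanium enolate (Me3SiCl, LiOi-Pr), gives the (R)-silyl enol ether F10. MeLi followed by 2-(tert-butyldimethylsilyloxy)ethyl trifluoromethanesulfonate alkylates it trans to the furan to give the ketone F11, and thermodynamic silylation (Me3SiCl, NaI, Et3N, MeCN) towards the more substituted enol returns 11.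

Further compounds
F1 | step 16 | 16,16-ethylenedioxy-17,20-dinorgibberella-2,6(7)-dien-19-oic acid 19,10-lactone | C1COC2(O1)C[C@]34C[C@H]2CC[C@H]3[C@@]12OC(=O)[C@@](C)([C@H]1C4=C)C=CC2
F2 | step 16 | 16,16-ethylenedioxy-7-hydroxy-17,20-dinorgibberell-2-en-19-oic acid 19,10-lactone (C6 epimers) | C1COC2(O1)C[C@]34C[C@H]2CC[C@H]3[C@@]12OC(=O)[C@@](C)([C@H]1C4CO)C=CC2
F3 | step 16 | 16,16-ethylenedioxy-7-oxo-17,20-dinorgibberell-2-en-19-oic acid 19,10-lactone (6β-formyl) | C1COC2(O1)C[C@]34C[C@H]2CC[C@H]3[C@@]12OC(=O)[C@@](C)([C@H]1[C@@H]4C=O)C=CC2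
F4 | step 16 | 16,16-ethylenedioxy-17,20-dinorgibberell-2-ene-7,19-dioic acid 19,10-lactone | C1COC2(O1)C[C@]34C[C@H]2CC[C@H]3[C@@]12OC(=O)[C@@](C)([C@H]1[C@@H]4C(=O)O)C=CC2
F5 | step 16 | 16,16-ethylenedioxy-1β-hydroxy-17,20-dinorgibberell-2-ene-7,19-dioic acid 19,10-lactone | C1COC2(O1)C[C@]34C[C@H]2CC[C@H]3[C@@]12OC(=O)[C@@](C)([C@H]1[C@@H]4C(=O)O)C=C[C@H]2O
F6 | step 15 | (2Z)-4-[2-(furan-2-yl)spiro[bicyclo[3.2.1]octane-6,2′-[1,3]dioxolan]-1-yl]-2-methylpenta-2,4-dien-1-ol | C1COC2(O1)C[C@]3(C(=C)/C=C(/C)CO)C[C@H]2CC[C@H]3c1ccco1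
F7 | step 15 | (2Z)-4-[2-(furan-2-yl)spiro[bicyclo[3.2.1]octane-6,2′-[1,3]dioxolan]-1-yl]-2-methylpenta-2,4-dienal | C1COC2(O1)C[C@]3(C(=C)/C=C(/C)C=O)C[C@H]2CC[C@H]3c1ccco1
F8 | step 15 | 3α,10α-epoxy-16,16-ethylenedioxy-17,20-dinorgibberella-1,6(7)-dien-19-al | C1COC2(O1)C[C@]34C[C@H]2CC[C@H]3[C@@]12O[C@H](C=C2)[C@@](C)(C=O)[C@H]1C4=C
F9 | step 15 | 3α,10α-epoxy-16,16-ethylenedioxy-17,20-dinorgibberella-1,6(7)-dien-19-oic acid | C1COC2(O1)C[C@]34C[C@H]2CC[C@H]3[C@@]12O[C@H](C=C2)[C@@](C)(C(=O)O)[C@H]1C4=C
F10 | step 4 | {[(3R)-3-(furan-2-yl)cyclohex-1-en-1-yl]oxy}trimethylsilane | C[Si](C)(C)OC1=C[C@H](c2ccco2)CCC1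
F11 | step 4 | (2S,3R)-2-[2-(tert-butyldimethylsilyloxy)ethyl]-3-(furan-2-yl)cyclohexan-1-one | CC(C)(C)[Si](C)(C)OCC[C@@H]1C(=O)CCC[C@H]1c1ccco1
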